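**Plan**

- Retrosynthetic cuts: the C15–O ester bond (oleoyl chloride), C13=C14 (phosphonoacetate olefination), C8=C17 (methylenation), C9–C11 (α′-alkylation of a ring B enone), C4–C18 and C4–C19 (carbonylation, then reductive methylation of a C4=C5 enoate), and C10–C20 together with C5–C20 (cyclopropane).
- Forward: rings A and B both come from 6-methoxy-1-tetralone (ketone carbon = C4, anisole carbon = C8). Asymmetric reduction, Birch reduction and ketalisation give a 5(10)-octalin whose only stereocentre is the C4 carbinol; the cyclopropane is then closed and reopened, ring A is finished, and the side chain is joined at C9 in the order C11–C13/C16, C17, C14–C15, oleoyl.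
- Enabling feature: the angular methyl C20 sits on C10, separated only by C5 from C4, the carbon that must become quaternary with the C19 carboxyl. An oxygen on C4 can therefore steer CH2 onto the C5=C10 bond shared by rings A and B, then (as a ketone) activate the C5–C20 bond for cleavage and hand C4 over to carbonylation.
- Stereochemistry: C4–OH (S) from catalytic transfer hydrogenation; C10 (β-methyl) from hydroxyl-directed methylene transfer; C5 (α-H) and C4 (α-methyl, β-carboxyl) from protonation and methylation anti to the C10 methyl; C9 (β side chain) from equilibration next to the C8 ketone; 13E from the phosphonate olefination; 9′Z bought in with oleoyl chloride.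
- C19 is carried as a 2-(trimethylsilyl)ethyl ester, so that the hindered acid can be released last by fluoride in the presence of the oleate.

Key step: step 4

Remark on the chemistry: positions are numbered as in the labdane skeleton (ring A = C1–C5, C10; ring B = C5–C10; C11–C16 side chain; C17 exocyclic methylene; C18 = 4α-methyl; C19 = 4β-carboxyl carbon; C20 = methyl on C10), and β is the face of C20. The target is read as 15-O-oleoyl isocupressic acid, 4S,5R,9S,10R, 13E, 9′Z. The ruthenium catalyst, PhNTf2, IBX, Dess–Martin periodinane and 2-(trimethylsilyl)ethanol are taken as commercial reagents.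

**Route**

Step 1
Reactants: 1 6-methoxy-1-tetralone
Product: 2 (S)-6-methoxy-1,2,3,4-tetrahydronaphthalen-1-ol
Conditions: RuCl[(S,S)-TsDPEN](p-cymene) (1 mol%), HCO2H/Et3N (5:2), 40 °C
Reagents that add atoms: none
Why: Noyori-type asymmetric transfer hydrogenation of an aryl ketone, in which the (S,S)-diamine ligand differentiates the ketone faces in the six-membered hydride/proton-transfer transition state and is expected to give the (S)-carbinol (the future 4β-oxygen), as for 1-tetralone itself.

Step 2
Reactants: 2 (S)-6-methoxy-1,2,3,4-tetrahydronaphthalen-1-ol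
Product: 4 (S)-6-methoxy-1,2,3,4,5,8-hexahydronaphthalen-1-ol, via lithium alkoxide 3 (not isolated)
Conditions: n-BuLi (1.05 equiv), THF, −78 °C; then Li, NH3(l), t-BuOH, −78 to −33 °C; isoprene, then NH4Cl
Reagents that add atoms: none
Why: Birch reduction of the anisole ring, with protonation at C9 and C6 (ortho and meta to the methoxy group) leaving the C7=C8 enol ether and the tetrasubstituted C5=C10 alkene; the benzylic oxygen is carried as its lithium alkoxide, which is not expelled from the arene radical anion, so the C4 configuration is kept.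

Step 3
Reactants: 4 (S)-6-methoxy-1,2,3,4,5,8-hexahydronaphthalen-1-ol
Product: 5 4β-hydroxy-5(10)-octalin 8-ethylene ketal
Conditions: HOCH2CH2OH (5 equiv), pyridinium p-toluenesulfonate (cat.), THF, rt
Reagents that add atoms: ethylene glycol, OCCO
Why: acid-catalysed transketalisation of the enol ether (C7 protonation, capture of the C8 oxocarbenium ion by the diol, loss of methanol) under an acid too weak to ionise the C4 allylic alcohol or to move the C5=C10 bond into conjugation.

Step 4
Reactants: 5 4β-hydroxy-5(10)-octalin 8-ethylene ketal; 6 diiodomethane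
Product: 9 5β,10β-methano-decalin-4β-ol 8-ethylene ketal, via ethylzinc alkoxide 7 (not isolated), via iodomethylzinc alkoxide 8 (not isolated)
Conditions: Et2Zn (2.5 equiv), CH2Cl2, −10 °C; then CH2I2 (5 equiv), −10 °C to rt; aq. NH4Cl
Reagents that add atoms: diiodomethane 6, ICI
Why: The alcohol is first converted into its ethylzinc alkoxide 7, and iodine/zinc exchange with CH2I2 gives the alkoxy(iodomethyl)zinc carbenoid 8, in which the electrophilic CH2 is held over the ring face that carries the C4 oxygen. Methylene is then transferred to the electron-rich tetrasubstituted C5=C10 bond in a concerted, butterfly-type [2+1] addition that forms C10–C20 and C5–C20 in one event; the closest known reaction type is the hydroxyl-directed Simmons–Smith cyclopropanation (diethylzinc variant) of cyclic allylic alcohols, ring-fusion octalinols included. The three-membered ring is closed by this suprafacial addition of one carbon across the alkene, not by a stepwise exo or endo cyclisation. The two new stereocentres, C5 and C10, are both controlled by the (S)-C4 carbinol through zinc coordination, so the cyclopropane is expected cis to the hydroxyl, which places C20 on the β face of C10. The step needs facial selectivity only: the alkene is the sole one present, the achiral dioxolane at C8 offers an oxygen on either face and cannot act as a biased director, and excess Et2Zn keeps the medium free of protic acid so that the ketal and the cyclopropylcarbinol survive.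

Step 5
Reactants: 9 5β,10β-methano-decalin-4β-ol 8-ethylene ketal
Product: 10 5β,10β-methano-decalin-4-one 8-ethylene ketal
Conditions: Dess–Martin periodinane, NaHCO3, CH2Cl2, 0 °C to rt
Reagents that add atoms: none
Why: Dess–Martin oxidation of a secondary alcohol under buffered, non-acidic conditions that spare the dioxolane and the cyclopropylcarbinyl system; the C4 stereocentre is erased on purpose after it has directed step 4.

Step 6
Reactants: 10 5β,10β-methano-decalin-4-one 8-ethylene ketal
Product: 12 10β-methyl-8,8-ethylenedioxy-octal-4-en-4-yl trifluoromethanesulfonate, via lithium enolate 11 (not isolated)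
Conditions: Li (2.2 equiv), NH3(l)/THF, t-BuOH (1.0 equiv), −78 °C; isoprene; NH3 removed; PhNTf2, THF, 0 °C to rt
Reagents that add atoms: N-phenylbis(trifluoromethanesulfonimide), O=S(=O)(N(c1ccccc1)S(=O)(=O)C(F)(F)F)C(F)(F)F
Why: dissolving-metal cleavage of a conjugated cyclopropyl ketone, in which the C5–C20 bond (the one aligned with the C4 carbonyl π system) breaks and C20 is protonated to the β-methyl on C10, followed by O-sulfonylation of the regiodefined C4–C5 lithium enolate (enolate trapping as an enol triflate); C10 keeps the configuration set in step 4.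

Step 7
Reactants: 12 10β-methyl-8,8-ethylenedioxy-octal-4-en-4-yl trifluoromethanesulfonate
Product: 13 2-(trimethylsilyl)ethyl 10β-methyl-8,8-ethylenedioxy-octal-4-ene-4-carboxylate
Conditions: Pd(OAc)2 (5 mol%), PPh3 (10 mol%), CO (1 atm), Me3SiCH2CH2OH, Et3N, DMF, 70 °C
Reagents that add atoms: carbon monoxide, [C-]#[O+]; 2-(trimethylsilyl)ethanol, C[Si](C)(C)CCO
Why: palladium-catalysed alkoxycarbonylation of an enol triflate (oxidative addition to zerovalent palladium, CO insertion, alcoholysis of the acyl complex) installs C19 as an ester that can later be cleaved at silicon, away from the hindered carbonyl group.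

Step 8
Reactants: 13 2-(trimethylsilyl)ethyl 10β-methyl-8,8-ethylenedioxy-octal-4-ene-4-carboxylate
Product: 15 2-(trimethylsilyl)ethyl 4α,10β-dimethyl-8,8-ethylenedioxy-5α-decalin-4β-carboxylate, via lithium ester enolate 14 (not isolated)
Conditions: Li (2.2 equiv), NH3(l)/THF, t-BuOH (1.0 equiv), −78 °C; isoprene; MeI (excess), −78 to −33 °C; NH4Cl
Reagents that add atoms: iodomethane, CI
Why: dissolving-metal reductive alkylation of an α,β-unsaturated ester, in which protonation of the β-carbon C5 from the α face (axial, anti to the C10 methyl) is expected to give the trans ring fusion and the exocyclic ester enolate is methylated from the equatorial α face because the axial β face is shielded by the 1,3-related C10 methyl, so that C18 is α and the C19 ester β.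

Step 9
Reactants: 15 2-(trimethylsilyl)ethyl 4α,10β-dimethyl-8,8-ethylenedioxy-5α-decalin-4β-carboxylate
Product: 16 2-(trimethylsilyl)ethyl 4α,10β-dimethyl-8-oxo-5α-decalin-4β-carboxylate
Conditions: 1 M aq. HCl, THF, rt
Reagents that add atoms: water, O
Why: acid-catalysed hydrolysis of the dioxolane, to which the neopentyl-type silylethyl ester and the quaternary centres are inert.

Step 10
Reactants: 16 2-(trimethylsilyl)ethyl 4α,10β-dimethyl-8-oxo-5α-decalin-4β-carboxylate
Product: 17 2-(trimethylsilyl)ethyl 4α,10β-dimethyl-8-oxo-5α-octal-6-ene-4β-carboxylate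
Conditions: IBX (2 equiv), DMSO/fluorobenzene, 75 °C
Reagents that add atoms: none
Why: IBX-mediated α,β-dehydrogenation of a ketone, which can only run toward C7–C6 because C10 is quaternary and which thereby blocks C7 and leaves C9 as the sole enolisable α-position.

Step 11
Reactants: 18 2-(2-bromoethyl)-2-methyl-1,3-dioxolane
Product: 19 2-(2-iodoethyl)-2-methyl-1,3-dioxolane
Conditions: NaI, NaHCO3 (cat.), acetone, reflux
Reagents that add atoms: sodium iodide, [Na+].[I-]
Why: Finkelstein halide exchange, driven by precipitation of NaBr, provides the more reactive primary iodide for the hindered alkylation.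

Step 12
Reactants: 17 2-(trimethylsilyl)ethyl 4α,10β-dimethyl-8-oxo-5α-octal-6-ene-4β-carboxylate; 19 2-(2-iodoethyl)-2-methyl-1,3-dioxolane
Product: 21 9α-[2-(2-methyl-1,3-dioxolan-2-yl)ethyl] derivative of enone 17, via lithium dienolate 20 (not isolated)
Conditions: LiN(i-Pr)2, THF, −78 °C; then 19, DMPU, −78 to 0 °C
Reagents that add atoms: 2-(2-iodoethyl)-2-methyl-1,3-dioxolane 19, CC1(CCI)OCCO1
Why: kinetic α′-deprotonation of the enone gives the cross-conjugated C8–C9 lithium dienolate, which is alkylated by the primary iodide in an SN2 reaction (enolate alkylation) expected to occur anti to the axial C10 methyl, giving the 9α epimer that is corrected in step 13.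

Step 13
Reactants: 21 9α-[2-(2-methyl-1,3-dioxolan-2-yl)ethyl] derivative of enone 17
Product: 23 2-(trimethylsilyl)ethyl 13,13-ethylenedioxy-8-oxo-14,15,17-trinorlabdan-19-oate (9β side chain), via 9α-alkyl saturated ketone 22 (not isolated)
Conditions: H2 (1 atm), Pd/C, EtOAc, rt; filtration; then NaOMe, MeOH, 50 °C
Reagents that add atoms: none
Why: catalytic hydrogenation of the disubstituted enone alkene followed by base-mediated epimerisation α to the C8 ketone, which under thermodynamic control should place the side chain in the equatorial 9β position, free of the 1,3-diaxial contacts with H5 and H7.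

Step 14
Reactants: 23 2-(trimethylsilyl)ethyl 13,13-ethylenedioxy-8-oxo-14,15,17-trinorlabdan-19-oate
Product: 24 2-(trimethylsilyl)ethyl 13,13-ethylenedioxy-14,15-dinorlabd-8(17)-en-19-oate
Conditions: Ph3PCH3Br, KOt-Bu, toluene, 0 to 80 °C
Reagents that add atoms: methyltriphenylphosphonium bromide, C[P+](c1ccccc1)(c1ccccc1)c1ccccc1.[Br-]
Why: Wittig methylenation with the unstabilised ylide, a standard way to convert hindered 8-oxo decalins into the exocyclic C8=C17 alkene, with C9 expected to stay in its stable equatorial configuration.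

Step 15
Reactants: 24 2-(trimethylsilyl)ethyl 13,13-ethylenedioxy-14,15-dinorlabd-8(17)-en-19-oate
Product: 25 2-(trimethylsilyl)ethyl 13-oxo-14,15-dinorlabd-8(17)-en-19-oate
Conditions: TsOH·H2O (cat.), THF/H2O, rt
Reagents that add atoms: water, O
Why: acid-catalysed hydrolysis of the side-chain dioxolane under conditions too mild to isomerise the 1,1-disubstituted C8=C17 alkene.

Step 16
Reactants: 25 2-(trimethylsilyl)ethyl 13-oxo-14,15-dinorlabd-8(17)-en-19-oate; 26 triethyl phosphonoacetate
Product: 27 15-ethyl 19-[2-(trimethylsilyl)ethyl] (13E)-labda-8(17),13-diene-15,19-dioate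
Conditions: NaH, 26, THF, 0 to 60 °C
Reagents that add atoms: triethyl phosphonoacetate 26, CCOC(=O)CP(=O)(OCC)OCC
Why: Horner–Wadsworth–Emmons olefination of the methyl ketone, in which the stabilised phosphonate anion should give mainly the E-trisubstituted enoate (ester trans to the larger C12 chain), the minor Z isomer to be removed by chromatography.

Step 17
Reactants: 27 15-ethyl 19-[2-(trimethylsilyl)ethyl] (13E)-labda-8(17),13-diene-15,19-dioate
Product: 28 2-(trimethylsilyl)ethyl (13E)-15-hydroxylabda-8(17),13-dien-19-oate
Conditions: i-Bu2AlH (2.5 equiv), CH2Cl2, −78 °C; aq. potassium sodium tartrate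
Reagents that add atoms: none
Why: hydride 1,2-reduction of the conjugated ethyl ester to the allylic alcohol, with the axial, neopentyl-type C19 ester expected to react far more slowly at low temperature.

Step 18
Reactants: 28 2-(trimethylsilyl)ethyl (13E)-15-hydroxylabda-8(17),13-dien-19-oate; 29 oleoyl chloride
Product: 30 2-(trimethylsilyl)ethyl (13E)-15-[(Z)-octadec-9-enoyloxy]labda-8(17),13-dien-19-oate
Conditions: 29 (1.1 equiv), pyridine, DMAP (cat.), CH2Cl2, 0 °C
Reagents that add atoms: oleoyl chloride 29, CCCCCCCC/C=C\CCCCCCCC(Cl)=O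
Why: DMAP-catalysed O-acylation of the primary allylic alcohol by the acid chloride (nucleophilic acyl substitution), the Z alkene being carried in unchanged from the acyl chloride.

Step 19
Reactants: 30 2-(trimethylsilyl)ethyl (13E)-15-[(Z)-octadec-9-enoyloxy]labda-8(17),13-dien-19-oate
Product: 31 (13E)-15-[(Z)-octadec-9-enoyloxy]labda-8(17),13-dien-19-oic acid (target)
Conditions: Bu4NF, THF, 0 °C to rt; then cold aq. NaHSO4
Reagents that add atoms: none
Why: fluoride-induced β-elimination of the 2-(trimethylsilyl)ethyl ester (attack at silicon, loss of ethene and Me3SiF) frees the hindered C19 carboxylate without nucleophilic attack at a carbonyl group, so the allylic oleate is expected to survive.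

**Compound list**

1 | 6-methoxy-1-tetralone (6-methoxy-3,4-dihydronaphthalen-1(2H)-one) | COc1ccc2C(=O)CCCc2c1 | starting material
2 | (S)-6-methoxy-1,2,3,4-tetrahydronaphthalen-1-ol | O[C@H]1CCCc2cc(OC)ccc21 | intermediate
3 | lithium alkoxide of 2 (formed in situ) | [Li+].[O-][C@H]1CCCc2cc(OC)ccc21 | intermediate
4 | (S)-6-methoxy-1,2,3,4,5,8-hexahydronaphthalen-1-ol (4β-hydroxy-8-methoxy-5(10),7-diene) | O[C@H]1CCCC2=C1CC=C(OC)C2 | intermediate
5 | 4β-hydroxy-5(10)-octalin 8-ethylene ketal, (5'S)-3',4',5',6',7',8'-hexahydro-1'H-spiro[[1,3]dioxolane-2,2'-naphthalen]-5'-ol | O[C@H]1CCCC2=C1CCC1(OCCO1)C2 | intermediate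
6 | diiodomethane | ICI | starting material
7 | ethylzinc alkoxide of 5 (formed in situ) | CC[Zn]O[C@H]1CCCC2=C1CCC1(OCCO1)C2 | intermediate
8 | (iodomethyl)zinc alkoxide of 5 (formed in situ) | IC[Zn]O[C@H]1CCCC2=C1CCC1(OCCO1)C2 | intermediate
9 | 5β,10β-methano-decalin-4β-ol 8-ethylene ketal (cyclopropane C5–C10–C20 cis to the C4 hydroxyl) | O[C@H]1CCC[C@@]23C[C@@]12CCC1(OCCO1)C3 | intermediate
10 | 5β,10β-methano-decalin-4-one 8-ethylene ketal | O=C1CCC[C@@]23C[C@@]12CCC1(OCCO1)C3 | intermediate
11 | lithium 10β-methyl-8,8-ethylenedioxy-octal-4-en-4-olate (C4–C5 enolate, formed in situ) | C[C@]12CCCC([O-])=C1CCC1(OCCO1)C2.[Li+] | intermediate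
12 | 10β-methyl-8,8-ethylenedioxy-octal-4-en-4-yl trifluoromethanesulfonate (C4=C5) | C[C@]12CCCC(OS(=O)(=O)C(F)(F)F)=C1CCC1(OCCO1)C2 | intermediate
13 | 2-(trimethylsilyl)ethyl 10β-methyl-8,8-ethylenedioxy-octal-4-ene-4-carboxylate (C4=C5) | C[C@]12CCCC(C(=O)OCC[Si](C)(C)C)=C1CCC1(OCCO1)C2 | intermediate
14 | lithium ester enolate C4=C19(OLi)(OCH2CH2SiMe3) with 5α-H (formed in situ) | C[C@]12CCCC(=C([O-])OCC[Si](C)(C)C)[C@@H]1CCC1(OCCO1)C2.[Li+] | intermediate
15 | 2-(trimethylsilyl)ethyl 4α,10β-dimethyl-8,8-ethylenedioxy-5α-decalin-4β-carboxylate | C[C@]12CCC[C@](C)(C(=O)OCC[Si](C)(C)C)[C@@H]1CCC1(OCCO1)C2 | intermediate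
16 | 2-(trimethylsilyl)ethyl 4α,10β-dimethyl-8-oxo-5α-decalin-4β-carboxylate | C[C@]12CCC[C@](C)(C(=O)OCC[Si](C)(C)C)[C@@H]1CCC(=O)C2 | intermediate
17 | 2-(trimethylsilyl)ethyl 4α,10β-dimethyl-8-oxo-5α-octal-6-ene-4β-carboxylate | C[C@]12CCC[C@](C)(C(=O)OCC[Si](C)(C)C)[C@@H]1C=CC(=O)C2 | intermediate
18 | 2-(2-bromoethyl)-2-methyl-1,3-dioxolane | CC1(CCBr)OCCO1 | starting material
19 | 2-(2-iodoethyl)-2-methyl-1,3-dioxolane | CC1(CCI)OCCO1 | intermediate
20 | lithium C8–C9 dienolate of 17 (formed in situ) | C[C@]12CCC[C@](C)(C(=O)OCC[Si](C)(C)C)[C@@H]1C=CC([O-])=C2.[Li+] | intermediate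
21 | 9α-[2-(2-methyl-1,3-dioxolan-2-yl)ethyl] derivative of enone 17 (9β-H) | C[C@]12CCC[C@](C)(C(=O)OCC[Si](C)(C)C)[C@@H]1C=CC(=O)[C@H]2CCC1(C)OCCO1 | intermediate
22 | 9α-alkyl saturated 8-ketone (9-epimer of 23, formed in situ) | C[C@]12CCC[C@](C)(C(=O)OCC[Si](C)(C)C)[C@@H]1CCC(=O)[C@H]2CCC1(C)OCCO1 | intermediate
23 | 2-(trimethylsilyl)ethyl 13,13-ethylenedioxy-8-oxo-14,15,17-trinorlabdan-19-oate (9β side chain, 9α-H) | C[C@]12CCC[C@](C)(C(=O)OCC[Si](C)(C)C)[C@@H]1CCC(=O)[C@@H]2CCC1(C)OCCO1 | intermediate
24 | 2-(trimethylsilyl)ethyl 13,13-ethylenedioxy-14,15-dinorlabd-8(17)-en-19-oate | C[C@]12CCC[C@](C)(C(=O)OCC[Si](C)(C)C)[C@@H]1CCC(=C)[C@@H]2CCC1(C)OCCO1 | intermediate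
25 | 2-(trimethylsilyl)ethyl 13-oxo-14,15-dinorlabd-8(17)-en-19-oate | C[C@]12CCC[C@](C)(C(=O)OCC[Si](C)(C)C)[C@@H]1CCC(=C)[C@@H]2CCC(C)=O | intermediate
26 | triethyl phosphonoacetate | CCOC(=O)CP(=O)(OCC)OCC | starting material
27 | 15-ethyl 19-[2-(trimethylsilyl)ethyl] (13E)-labda-8(17),13-diene-15,19-dioate | C[C@]12CCC[C@](C)(C(=O)OCC[Si](C)(C)C)[C@@H]1CCC(=C)[C@@H]2CC/C(C)=C/C(=O)OCC | intermediate
28 | 2-(trimethylsilyl)ethyl (13E)-15-hydroxylabda-8(17),13-dien-19-oate | C[C@]12CCC[C@](C)(C(=O)OCC[Si](C)(C)C)[C@@H]1CCC(=C)[C@@H]2CC/C(C)=C/CO | intermediate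
29 | oleoyl chloride ((Z)-octadec-9-enoyl chloride) | CCCCCCCC/C=C\CCCCCCCC(Cl)=O | starting material
30 | 2-(trimethylsilyl)ethyl (13E)-15-[(Z)-octadec-9-enoyloxy]labda-8(17),13-dien-19-oate | C[C@]12CCC[C@](C)(C(=O)OCC[Si](C)(C)C)[C@@H]1CCC(=C)[C@@H]2CC/C(C)=C/COC(=O)CCCCCCC/C=C\CCCCCCCC | intermediate
31 | (13E)-15-[(Z)-octadec-9-enoyloxy]labda-8(17),13-dien-19-oic acid (4S,5R,9S,10R) | C[C@]12CCC[C@](C)(C(=O)O)[C@@H]1CCC(=C)[C@@H]2CC/C(C)=C/COC(=O)CCCCCCC/C=C\CCCCCCCC | target

**Step count and risks**

Total step count: 19. Longest linear sequence: 18 steps (steps 1–10 and 12–19, from 6-methoxy-1-tetralone); step 11 is a one-step branch.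

Steps most likely to fail:

Step 12 (α′-alkylation at C9). The SN2 reaction at the enolate carbon next to the quaternary C10 may be slow, so that elimination of HI from the iodide and proton exchange between enolate and product (recovered or polyalkylated enone) take over. The fallback forms the C9–C11 bond at a carbonyl electrophile instead. It sets out from enone 17: the lithium dienolate 20 is treated at −78 °C with (2-methyl-1,3-dioxolan-2-yl)acetaldehyde F1, itself obtained by i-Bu2AlH reduction of commercial ethyl (2-methyl-1,3-dioxolan-2-yl)acetate at −78 °C. This aldol addition should give the 11-hydroxy aldol adduct F2 as a mixture at C9 and C11. Dehydration with methyl N-(triethylammoniosulfonyl)carbamate (Burgess reagent) should then give the cross-conjugated 9(11)-alkylidene dienone F3. Hydrogenation over Pd/C saturates both C6=C7 and C9=C11, and NaOMe in MeOH equilibrates C9, which brings the material back to the route at ketone 23.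

Step 8 (reductive methylation). Excess lithium may over-reduce the ester, the ester enolate may be protonated by ammonia before methyl iodide reaches it (unmethylated ester), or facial control in the protonation at C5 may be insufficient. The fallback separates reduction and alkylation. It sets out from enoate 13: hydrogenation of the tetrasubstituted alkene with [Ir(cod)(PCy3)(py)]PF6 under H2 pressure in CH2Cl2 should deliver both hydrogens from the α face, opposite the C10 methyl, to give the saturated 5α-H 4β-ester F4. Deprotonation with LiN(i-Pr)2 in THF at −78 °C and methylation with MeI/DMPU from the equatorial α face then rejoin the route at ester 15.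

Step 6 (reductive ring opening with in-flask triflation). The lithium amide or alkoxide formed beside the enolate may consume PhNTf2 or let the enolate equilibrate toward C3, and O-sulfonylation of the tetrasubstituted enolate may be slow. The fallback sets out from cyclopropyl ketone 10: the same Li/NH3 opening is quenched with Me3SiCl/Et3N to give the isolable trimethylsilyl enol ether F5, which is purified. The salt-free lithium enolate 11 is regenerated from it with MeLi in THF and sulfonylated with the more reactive N-(5-chloro-2-pyridyl)bis(trifluoromethanesulfonimide), which returns to enol triflate 12.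

Further compounds
F1 | step 12 | (2-methyl-1,3-dioxolan-2-yl)acetaldehyde | CC1(CC=O)OCCO1
F2 | step 12 | 9-[1-hydroxy-2-(2-methyl-1,3-dioxolan-2-yl)ethyl] derivative of enone 17 (mixture at C9 and C11, both centres removed later) | C[C@]12CCC[C@](C)(C(=O)OCC[Si](C)(C)C)[C@@H]1C=CC(=O)C2C(O)CC1(C)OCCO1
F3 | step 12 | 9(11)-alkylidene dienone, 9-[2-(2-methyl-1,3-dioxolan-2-yl)ethylidene] derivative of enone 17 (alkene geometry not fixed, removed on hydrogenation) | C[C@]12CCC[C@](C)(C(=O)OCC[Si](C)(C)C)[C@@H]1C=CC(=O)C2=CCC1(C)OCCO1
F4 | step 8 | 2-(trimethylsilyl)ethyl 10β-methyl-8,8-ethylenedioxy-4α-H,5α-H-decalin-4β-carboxylate | C[C@]12CCC[C@H](C(=O)OCC[Si](C)(C)C)[C@@H]1CCC1(OCCO1)C2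
F5 | step 6 | 10β-methyl-8,8-ethylenedioxy-4-(trimethylsilyloxy)octal-4-ene (C4=C5 silyl enol ether) | C[C@]12CCCC(O[Si](C)(C)C)=C1CCC1(OCCO1)C2
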